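Remark on the chemistry: ring B of 21 and 24 is written as the enol tautomer of the target SMILES; the tautomers interconvert and the route does not depend on which one predominates. Oxime 10 is used as its E/Z mixture.

## Analysis of the target

- Target 24 consists of two six-membered carbocycles joined through one methylene carbon. It has no stereocentre, because the only sp3 ring carbon carries two identical methyl groups.
- Ring A is an aromatic acylphloroglucinol. Its butanoyl-bearing carbon lies between two C–OH carbons, a third C–OH is para to the acyl group, and the remaining two carbons are one C–H and the bridge-bearing carbon.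
- Ring B is the enolised form of a 2-acyl-4,4-dimethylcyclohexane-1,3,5-trione. The quaternary C(CH3)2 carbon lies between two enolic C–OH carbons, and the propanoyl-bearing and bridge-bearing carbons flank the remaining ring carbonyl.
- The sensitive elements are the electron-rich polyphenol (oxidation), the β-triketone (retro-Claisen cleavage, O-alkylation) and the two bonds to the bridging CH2, which form reversibly and can scramble in alkali.
- Three things make the synthesis hard: joining two similarly nucleophilic rings through one carbon without homodimers, placing exactly two methyl groups on one carbon of ring B, and securing the 1-acyl-2,4,6-trioxygenated pattern of ring A.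
- The strategy rests on ring A. Its butanoyl-bearing carbon and one neighbouring C–OH carbon form an ortho-hydroxyaryl ketone, which is the N–O cleavage product of a 3-propyl-1,2-benzisoxazole. That heterocycle forms in one step when an aryne located at exactly these two carbons captures a four-carbon nitrile oxide.

## Retrosynthetic reasoning

**24 to 17, 21 and 22.** The first cut breaks both C–C bonds of the bridging carbon, one to ring A and one to ring B. Each bond joins the methylene carbon to the nucleophilic α-carbon of a vinylogous acid, so both can be made by enol and phenol chemistry without protecting groups. The cut divides 24 into two halves of similar size, 17 and 21, which already carry all their oxygen atoms and acyl groups. Forward, 22 must condense with 21 to the methylidene trione 23, and the free ring carbon of 17 must then add to it in preference to self-coupling of either half.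

**21 to 20, then to 18 and 19.** The two C–CH3 bonds at the quaternary carbon of ring B are cut, which returns the dienone to the aromatic acylphloroglucinol 20. The aryl–acyl bond of 20 is then cut to give 18 and 19. The quaternary carbon is the only part of ring B that does not come directly from 18, so its removal exposes a one-step Friedel–Crafts product. Forward, the methylation must put two methyl groups on the same ring carbon and then stop.

**17 to 16.** The two hydroxyl groups outside the ortho-hydroxy ketone unit are capped as O–CH3. Free phenols cannot pass through organolithium and aryne chemistry. Methyl is the smallest cap, which matters because one of these oxygens sits beside the reacting aryne carbon. Forward, a double aryl methyl ether cleavage is carried out on a simple ketone before any sensitive part of 24 exists.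

**16 to 14 by way of 15.** The ketone oxygen is exchanged for N–H (15), and the nitrogen is then bonded to the neighbouring phenol oxygen, closing the isoxazole ring of 14. No skeletal bond changes. The ortho-hydroxy ketone simply becomes a heteroaromatic ring that a cycloaddition can build. Forward, hydrogenolysis must cleave only the N–O bond, and hydrolysis then frees the ketone.

**14 to 12 and 13, and so to 8 and 11.** This is the disconnection that carries the route. The C3–C3a and O1–C7a bonds of 14 are cut together. The acyl carbon and the phenol oxygen therefore arrive as one three-atom unit on two adjacent aryl carbons, whose positions are fixed by the silyl and triflate groups of 8. The aryl ketone is installed masked, under near-neutral conditions, with no electrophilic acylation of a polyoxygenated arene. Forward, 12 and 13 must be generated at matched rates and joined with the oxygen on the aryne carbon remote from the flanking methoxy group.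

**8 to 1 by way of 7, 6 and 2.** The S–O bond of the triflate is cut to the phenoxide 7, the carbamate 6 is its protected form, and the aryl C–Si bond of 6 is cut to carbamate 2, which comes from 1. The carbamate serves twice: it directs metalation to the carbon between itself and a methoxy group, and it leaves under mild base so that the silylphenol need not be isolated.

**11 to 9 by way of 10.** The C–Cl bond is cut to oxime 10 and the C=N bond to aldehyde 9. The four carbons of the butanoyl group thus come from a commodity aldehyde.

## Alternatives that were turned down

**Alternative 1: dearomative gem-dimethylation of an aromatic dimer.**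
- Disconnection: the two C–CH3 bonds at the quaternary carbon of ring B are cut last, on a fully aromatic methylene-bridged dimer A2 whose ring A phenols are benzylated.
- Forward key step: alkoxide-mediated double C-methylation of the single free ring carbon of the ring B half of A2 dearomatises it to the dienone A1. Hydrogenolysis of three benzyl ethers would then give 24.
- For it: the ring B half of A2 has only one free carbon, so methylation can only end in the gem-dimethyl group. That is cleaner than the methylation of 20, which has two free carbons. The route is also shorter.
- Against it: A2 still requires an unsymmetrical methylene coupling. With ring A benzylated it is no longer a carbon nucleophile, so the bridge must come from a benzylic electrophile on ring A attacking 20, which has two equivalent nucleophilic carbons. The statistical problem is moved, not removed. Three free phenols of ring B compete for the methylating agent on a late, valuable intermediate.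
- Comparison: Alternative 1 is stronger on step count and on the selectivity of the methylation. The chosen route offers methylation on a cheap early compound, where a mixture costs little, and a ring A that is never exposed to a methylating agent.

**Alternative 2: vinylketene and siloxyalkyne annulation.**
- Disconnection: three ring bonds of ring B, namely both bonds of the ring carbonyl carbon and one further bond.
- Forward key step: heating cyclobutenone A4 with siloxyalkyne A5 opens A4 to a vinylketene, which adds to the alkyne. The new four-membered ring opens and recloses by 6π electrocyclisation. The quaternary carbon blocks aromatisation, so the sequence stops at dienone A3.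
- For it: the bridge carbon is already in A5 and the quaternary carbon in A4. Neither a statistical coupling nor a methylation selectivity problem arises, and the regiochemistry of ring B follows from the mechanism.
- Against it: A3 lacks both acyl groups and carries five O-alkyl or O-silyl groups. Two enol ethers must be unmasked, ring B propanoylated, ring A butanoylated, and three aryl methyl ethers cleaved by a strong Lewis acid in the presence of the trione and the labile bridge bonds. A4 and A5 each need several steps. The electrocyclisation must close onto a fully substituted alkene terminus.
- Comparison: Alternative 2 is stronger on the unsymmetrical connection. The chosen route is shorter after its key step, uses simpler building blocks, and finishes all harsh deprotection before the two halves meet.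

**Alternative 3: acylketene and keto ester annulation.**
- Disconnection: two bonds of ring B, one from the bridge-bearing carbon to the ring carbonyl carbon and one from the propanoyl-bearing carbon to a C–OH carbon.
- Forward key step: the enolate of keto ester A7 is C-acylated by the acylketene released on heating dioxinone A8. The resulting triketo ester closes by Dieckmann condensation to A6.
- For it: the quaternary carbon, the bridge and the propanoyl group are all present when ring B forms. A7 has only one enolisable position. A6 is more advanced than A3.
- Against it: acylketenes tend to acylate enolates on oxygen. The α,α-dimethyl β-keto ester is prone to retro-Claisen cleavage under the hot basic conditions. The Dieckmann step needs a stabilised diketone enolate to attack a hindered ester. After A6, butanoylation of ring A competes with acylation of the ring B enols, and three methyl ethers must still be cleaved on the complete skeleton.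
- Comparison: Alternative 3 avoids both statistical steps of the chosen route. The chosen route relies on better-precedented bond formations and removes its methyl ethers at the stage of the simple ketone 16.

Key step: step 6

## Route

Step 1
Reactants: 1 3,5-dimethoxyphenol
Product: 2 3,5-dimethoxyphenyl N-(propan-2-yl)carbamate
Conditions: i-PrNCO, Et3N (cat.), CH2Cl2, rt
Reagents that add atoms: isopropyl isocyanate, CC(C)N=C=O
Why: Amine-catalysed addition of a phenol O–H to an isocyanate (carbamoylation) is clean and touches nothing else. The secondary carbamate is chosen because it can later be removed by mild base.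

Step 2
Reactants: 2 3,5-dimethoxyphenyl N-(propan-2-yl)carbamate
Product: 6 3,5-dimethoxy-2-(trimethylsilyl)phenyl N-(propan-2-yl)carbamate, via N-silyl carbamate 3 (not isolated), via aryllithium 4 (not isolated), via disilyl carbamate 5 (not isolated)
Conditions: TBSOTf, TMEDA, Et2O, 0 °C to rt; n-BuLi (2.1 equiv), TMEDA, −78 °C; TMSCl, −78 °C to rt; cold aq NaHSO4 (short contact)
Reagents that add atoms: chlorotrimethylsilane, C[Si](C)(C)Cl; tert-butyldimethylsilyl trifluoromethanesulfonate, CC(C)(C)[Si](C)(C)OS(=O)(=O)C(F)(F)F (its silyl group is carried only by 3, 4 and 5); n-butyllithium, [Li]CCCC (its lithium is carried only by 4)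
Why: This is a carbamate-directed ortho-metalation after transient N-silylation of the N–H. Lithiation should occur at the carbon flanked by the carbamate oxygen and a methoxy group, where the stronger director and a second director cooperate, not between the two methoxy groups. TMSCl traps the aryllithium at −78 °C before any anionic Fries shift, and the N–Si bond is hydrolysed on work-up.

Step 3
Reactants: 6 3,5-dimethoxy-2-(trimethylsilyl)phenyl N-(propan-2-yl)carbamate
Product: 8 3,5-dimethoxy-2-(trimethylsilyl)phenyl trifluoromethanesulfonate, via silylphenoxide 7 (not isolated)
Conditions: Et2NH, DBU, MeCN, 40 °C; then PhNTf2, rt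
Reagents that add atoms: N-phenylbis(trifluoromethanesulfonimide), O=S(=O)(N(c1ccccc1)S(=O)(=O)C(F)(F)F)C(F)(F)F
Why: DBU deprotonates the carbamate N–H and the phenoxide 7 is expelled by E1cB elimination, while Et2NH traps the isocyanate as a urea. The phenoxide is then triflated in the same flask by sulfonyl transfer from PhNTf2, so the acid-sensitive silylphenol is never isolated.

Step 4
Reactants: 9 butanal
Product: 10 butanal oxime (E/Z mixture)
Conditions: NH2OH (50% aq), EtOH, 0 °C to rt
Reagents that add atoms: hydroxylamine, NO
Why: Condensation of an aldehyde with hydroxylamine gives the oxime. Both geometric isomers are usable because the geometry is lost at the nitrile oxide stage.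

Step 5
Reactants: 10 butanal oxime (E/Z mixture)
Product: 11 (Z)-N-hydroxybutanimidoyl chloride
Conditions: NCS, DMF, rt (trace HCl to initiate); used crude and cold
Reagents that add atoms: N-chlorosuccinimide, O=C1CCC(=O)N1Cl
Why: Electrophilic chlorination of an aldoxime at the oxime carbon is the standard route to hydroximoyl chlorides, which adopt the Z geometry with chlorine and hydroxyl on the same side. The aliphatic chloride is only moderately stable, so it is not stored.

Step 6
Reactants: 8 3,5-dimethoxy-2-(trimethylsilyl)phenyl trifluoromethanesulfonate; 11 (Z)-N-hydroxybutanimidoyl chloride
Product: 14 4,6-dimethoxy-3-propyl-1,2-benzisoxazole, via 3,5-dimethoxybenzyne 12 (not isolated), via butanenitrile oxide 13 (not isolated)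
Conditions: CsF (6 equiv), MeCN, rt; 11 (2 equiv) added by syringe pump over several hours
Reagents that add atoms: none
Why: Fluoride attacks the silicon of 8 and the aryl anion expels triflate to give aryne 12, while the same fluoride dehydrochlorinates 11 to nitrile oxide 13, so both partners are formed at low concentration in one flask. They combine in a 1,3-dipolar [3+2] cycloaddition, the known route from silylaryl triflates and hydroximoyl chlorides to 1,2-benzisoxazoles. The isoxazole ring is closed by this intermolecular cycloaddition, which forms the C3–C3a and O1–C7a bonds in one, probably asynchronous, event; no tethered cyclisation is involved and no stereocentre is created. The step needs regioselectivity: the oxide oxygen must bond to the aryne carbon remote from the neighbouring methoxy group and the nitrile carbon to the carbon beside it. The σ-withdrawing methoxy group at C3 of 12 makes C1 the more electrophilic terminus and lets C2 carry the developing negative charge, which directs the nucleophilic oxygen of 13 to C1. The second methoxy group, para to C2, exerts a weaker opposing pull, and the propyl group ends up next to a methoxy group, so some of the other regioisomer must be expected and removed by chromatography. Slow addition of 11 keeps 13 dilute and limits its dimerisation.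

Step 7
Reactants: 14 4,6-dimethoxy-3-propyl-1,2-benzisoxazole
Product: 16 1-(2-hydroxy-4,6-dimethoxyphenyl)butan-1-one, via ketimine 15 (not isolated)
Conditions: H2 (1 atm), Raney Ni, EtOH, rt; then 2 M aq HCl, THF, 50 °C
Reagents that add atoms: water, O
Why: Catalytic hydrogenolysis of the weak N–O bond of a 1,2-benzisoxazole gives the hydrogen-bonded ortho-hydroxyaryl N–H ketimine, which is conjugated and hindered and should resist further reduction. Aqueous acid then hydrolyses the imine to the ketone, and the methyl ethers and the arene are untouched.

Step 8
Reactants: 16 1-(2-hydroxy-4,6-dimethoxyphenyl)butan-1-one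
Product: 17 1-(2,4,6-trihydroxyphenyl)butan-1-one
Conditions: BBr3 (6 equiv), CH2Cl2, −78 °C to reflux; H2O quench
Reagents that add atoms: none
Why: This is a Lewis acid cleavage of aryl methyl ethers by BBr3. The methoxy group ortho to the carbonyl is cleaved readily through a boron chelate, and excess reagent with warming is used for the less basic para methoxy group.

Step 9
Reactants: 18 phloroglucinol; 19 propanoyl chloride
Product: 20 1-(2,4,6-trihydroxyphenyl)propan-1-one
Conditions: AlCl3, PhNO2, rt to 60 °C; ice, aq HCl
Reagents that add atoms: none
Why: Friedel–Crafts C-acylation of the symmetrical triphenol can give only one monoacyl product. The first acyl group deactivates the ring, so one equivalent of 19 should stop at monoacylation.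

Step 10
Reactants: 20 1-(2,4,6-trihydroxyphenyl)propan-1-one
Product: 21 3,5-dihydroxy-4,4-dimethyl-2-propanoylcyclohexa-2,5-dien-1-one
Conditions: NaOMe (3 equiv), MeI (2.2 equiv), MeOH, 0 °C to rt; aq HCl
Reagents that add atoms: iodomethane, CI
Why: This is a dearomative C-methylation of the acylphloroglucinol polyanion. The first methyl group makes its ring carbon the more electron-rich enolate terminus, so the second methyl group should enter at the same carbon and give the gem-dimethyl dienone. Limiting the iodomethane restrains methylation at the remaining ring C–H.

Step 11
Reactants: 17 1-(2,4,6-trihydroxyphenyl)butan-1-one; 21 3,5-dihydroxy-4,4-dimethyl-2-propanoylcyclohexa-2,5-dien-1-one; 22 formaldehyde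
Product: 24 2-[(3-butanoyl-2,4,6-trihydroxyphenyl)methyl]-3,5-dihydroxy-4,4-dimethyl-6-propanoylcyclohexa-2,5-dien-1-one (CNP0330971.0), via methylidene trione 23 (not isolated)
Conditions: 17 (3 equiv), 21 (1 equiv), 22 (37% aq, 1 equiv), 1% aq KOH, 0 °C to rt; then 1 M HCl
Reagents that add atoms: none
Why: Knoevenagel condensation of the free ring carbon of 21 with 22 gives enone 23, and the phenolate of 17 adds through its free ring carbon (Michael addition, then re-aromatisation). This is the classical methylene bridging of acylphloroglucinols. Excess 17, whose two free ring carbons are equivalent, should favour the mixed dimer over self-coupling of 21 and over a second alkylation of 24; no stereocentre is formed.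

## Compound list

1 | 3,5-dimethoxyphenol | COc1cc(O)cc(OC)c1 | starting material
2 | 3,5-dimethoxyphenyl N-(propan-2-yl)carbamate | COc1cc(OC)cc(OC(=O)NC(C)C)c1 | intermediate
3 | 3,5-dimethoxyphenyl N-(tert-butyldimethylsilyl)-N-(propan-2-yl)carbamate (formed in the flask in step 2) | COc1cc(OC)cc(OC(=O)N(C(C)C)[Si](C)(C)C(C)(C)C)c1 | intermediate
4 | {2-[(tert-butyldimethylsilyl)(propan-2-yl)carbamoyloxy]-4,6-dimethoxyphenyl}lithium (formed in the flask in step 2) | COc1cc(OC)c([Li])c(OC(=O)N(C(C)C)[Si](C)(C)C(C)(C)C)c1 | intermediate
5 | 3,5-dimethoxy-2-(trimethylsilyl)phenyl N-(tert-butyldimethylsilyl)-N-(propan-2-yl)carbamate (formed in the flask in step 2) | COc1cc(OC)c([Si](C)(C)C)c(OC(=O)N(C(C)C)[Si](C)(C)C(C)(C)C)c1 | intermediate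
6 | 3,5-dimethoxy-2-(trimethylsilyl)phenyl N-(propan-2-yl)carbamate | COc1cc(OC)c([Si](C)(C)C)c(OC(=O)NC(C)C)c1 | intermediate
7 | 3,5-dimethoxy-2-(trimethylsilyl)phenol (present in step 3 as its DBU-H+ phenoxide) | COc1cc(OC)c([Si](C)(C)C)c(O)c1 | intermediate
8 | 3,5-dimethoxy-2-(trimethylsilyl)phenyl trifluoromethanesulfonate | COc1cc(OC)c([Si](C)(C)C)c(OS(=O)(=O)C(F)(F)F)c1 | intermediate
9 | butanal | CCCC=O | starting material
10 | butanal oxime (E/Z mixture) | CCCC=NO | intermediate
11 | (Z)-N-hydroxybutanimidoyl chloride | CCC/C(Cl)=N/O | intermediate
12 | 3,5-dimethoxybenzyne (formed in the flask in step 6) | COC1=CC(OC)=CC#C1 | intermediate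
13 | butanenitrile oxide (formed in the flask in step 6) | CCCC#[N+][O-] | intermediate
14 | 4,6-dimethoxy-3-propyl-1,2-benzisoxazole | CCCc1noc2cc(OC)cc(OC)c12 | intermediate
15 | 2-(1-iminobutyl)-3,5-dimethoxyphenol (formed in the flask in step 7) | CCCC(=N)c1c(O)cc(OC)cc1OC | intermediate
16 | 1-(2-hydroxy-4,6-dimethoxyphenyl)butan-1-one | CCCC(=O)c1c(O)cc(OC)cc1OC | intermediate
17 | 1-(2,4,6-trihydroxyphenyl)butan-1-one | CCCC(=O)c1c(O)cc(O)cc1O | intermediate
18 | phloroglucinol | Oc1cc(O)cc(O)c1 | starting material
19 | propanoyl chloride | CCC(=O)Cl | starting material
20 | 1-(2,4,6-trihydroxyphenyl)propan-1-one | CCC(=O)c1c(O)cc(O)cc1O | intermediate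
21 | 3,5-dihydroxy-4,4-dimethyl-2-propanoylcyclohexa-2,5-dien-1-one | CCC(=O)C1=C(O)C(C)(C)C(O)=CC1=O | intermediate
22 | formaldehyde | C=O | starting material
23 | 3-hydroxy-4,4-dimethyl-6-methylidene-2-propanoylcyclohex-2-ene-1,5-dione (formed in the flask in step 11) | CCC(=O)C1=C(O)C(C)(C)C(=O)C(=C)C1=O | intermediate
24 | 2-[(3-butanoyl-2,4,6-trihydroxyphenyl)methyl]-3,5-dihydroxy-4,4-dimethyl-6-propanoylcyclohexa-2,5-dien-1-one | CCCC(=O)c1c(O)cc(O)c(CC2=C(O)C(C)(C)C(O)=C(C(=O)CC)C2=O)c1O | target

## Step count and least certain steps

Total step count: 11. Longest linear sequence: 7 (steps 1, 2, 3, 6, 7, 8, 11).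

**Step 6 (key step).** The most likely failure is insufficient regiocontrol in the cycloaddition, because the steric demand of the propyl group and the remote methoxy group both work against the directing methoxy group. A second failure is loss of the dipole by dimerisation if it forms faster than the aryne. The fallback abandons the aryne construction of the aryl ketone. It sets out from 1, which is heated with butanoic acid in BF3·OEt2. O-acylation gives 3,5-dimethoxyphenyl butanoate F1, which undergoes Fries rearrangement in the same medium; ortho migration is favoured by chelation between the phenol oxygen and the new carbonyl. The route is rejoined at 16.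

**Step 11.** The most likely failure is self-coupling of either half in competition with cross-coupling, made worse by reversible Michael addition in alkali, which scrambles the bridge, and by a second alkylation at the remaining ring A C–H. The fallback separates electrophile formation from the coupling. It sets out from 21, which undergoes a Mannich reaction with N,N-dimethylmethyleneiminium iodide to give 6-[(dimethylamino)methyl]-3,5-dihydroxy-4,4-dimethyl-2-propanoylcyclohexa-2,5-dien-1-one F2. Heating F2 with excess 17 in dioxane eliminates the amine, releasing 23 slowly in the absence of free 21. Capture by 17 rejoins the route at 24.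

**Step 10.** The most likely failure is over-methylation at the second free ring carbon and competing O-methylation, which would leave the gem-dimethyl compound as one component of a mixture. The fallback blocks the second carbon with a removable ester. It sets out from 19, which acylates purchased methyl 2,4,6-trihydroxybenzoate F3 under AlCl3 to give methyl 2,4,6-trihydroxy-3-propanoylbenzoate F4. NaOMe and MeI then methylate the single free ring carbon twice, giving methyl 2,4-dihydroxy-3,3-dimethyl-6-oxo-5-propanoylcyclohexa-1,4-diene-1-carboxylate F5. Saponification with aqueous NaOH, then acidification and warming, removes the ester carbon by decarboxylation and rejoins the route at 21.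

**Step 2.** The most likely failure is metalation at the carbon between the two methoxy groups, or protodesilylation of the very electron-rich aryl–silicon bond during the acidic work-up. The fallback fixes the position of the anion by halogen–metal exchange. It sets out from 1, which is brominated ortho to the hydroxyl group (NBS, cat. i-Pr2NH, CH2Cl2) to give 2-bromo-3,5-dimethoxyphenol F6. O-silylation with hexamethyldisilazane gives (2-bromo-3,5-dimethoxyphenoxy)trimethylsilane F7. n-BuLi at −78 °C effects bromine–lithium exchange and retro-Brook migration of silicon from oxygen to carbon, giving the lithium salt of 7. Tf2O then triflates it, and the route is rejoined at 8, which also bypasses step 3.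

**Step 8.** The most likely failure is incomplete cleavage of the methoxy group para to the ketone, whose oxygen is a poorly basic vinylogous ester, or loss of the acyl group on prolonged exposure to the Lewis acid. The fallback demethylates before the ketone is unmasked. It sets out from 14, whose ordinary aryl methyl ethers are cleaved by BBr3 to give 3-propyl-1,2-benzisoxazole-4,6-diol F8. Hydrogenolysis of the N–O bond of F8 over Raney Ni and acid hydrolysis of the imine then rejoin the route at 17.

## Further compounds

F1 | step 6 | 3,5-dimethoxyphenyl butanoate | CCCC(=O)Oc1cc(OC)cc(OC)c1
F2 | step 11 | 6-[(dimethylamino)methyl]-3,5-dihydroxy-4,4-dimethyl-2-propanoylcyclohexa-2,5-dien-1-one | CCC(=O)C1=C(O)C(C)(C)C(O)=C(CN(C)C)C1=O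
F3 | step 10 | methyl 2,4,6-trihydroxybenzoate | COC(=O)c1c(O)cc(O)cc1O
F4 | step 10 | methyl 2,4,6-trihydroxy-3-propanoylbenzoate | CCC(=O)c1c(O)cc(O)c(C(=O)OC)c1O
F5 | step 10 | methyl 2,4-dihydroxy-3,3-dimethyl-6-oxo-5-propanoylcyclohexa-1,4-diene-1-carboxylate | CCC(=O)C1=C(O)C(C)(C)C(O)=C(C(=O)OC)C1=O
F6 | step 2 | 2-bromo-3,5-dimethoxyphenol | COc1cc(OC)c(Br)c(O)c1
F7 | step 2 | (2-bromo-3,5-dimethoxyphenoxy)trimethylsilane | COc1cc(OC)c(Br)c(O[Si](C)(C)C)c1
F8 | step 8 | 3-propyl-1,2-benzisoxazole-4,6-diol | CCCc1noc2cc(O)cc(O)c12
A1 | alternative 1 | 2-{[2,4,6-tris(benzyloxy)-3-butanoylphenyl]methyl}-3,5-dihydroxy-4,4-dimethyl-6-propanoylcyclohexa-2,5-dien-1-one | CCCC(=O)c1c(OCc2ccccc2)cc(OCc2ccccc2)c(CC2=C(O)C(C)(C)C(O)=C(C(=O)CC)C2=O)c1OCc1ccccc1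
A2 | alternative 1 | 1-{2,4,6-tris(benzyloxy)-3-[(2,4,6-trihydroxy-3-propanoylphenyl)methyl]phenyl}butan-1-one | CCCC(=O)c1c(OCc2ccccc2)cc(OCc2ccccc2)c(Cc2c(O)cc(O)c(C(=O)CC)c2O)c1OCc1ccccc1
A3 | alternative 2 | 5-ethoxy-6,6-dimethyl-3-(triisopropylsilyloxy)-2-(2,4,6-trimethoxybenzyl)cyclohexa-2,4-dien-1-one | CCOC1=CC(O[Si](C(C)C)(C(C)C)C(C)C)=C(Cc2c(OC)cc(OC)cc2OC)C(=O)C1(C)C
A4 | alternative 2 | 3-ethoxy-4,4-dimethylcyclobut-2-en-1-one | CCOC1=CC(=O)C1(C)C
A5 | alternative 2 | triisopropyl{[3-(2,4,6-trimethoxyphenyl)prop-1-yn-1-yl]oxy}silane | COc1cc(OC)c(CC#CO[Si](C(C)C)(C(C)C)C(C)C)c(OC)c1
A6 | alternative 3 | 3,5-dihydroxy-4,4-dimethyl-2-propanoyl-6-(2,4,6-trimethoxybenzyl)cyclohexa-2,5-dien-1-one | COc1cc(OC)c(CC2=C(O)C(C)(C)C(O)=C(C(=O)CC)C2=O)c(OC)c1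
A7 | alternative 3 | methyl 2,2-dimethyl-3-oxo-5-(2,4,6-trimethoxyphenyl)pentanoate | COC(=O)C(C)(C)C(=O)CCc1c(OC)cc(OC)cc1OC
A8 | alternative 3 | 6-ethyl-2,2-dimethyl-4H-1,3-dioxin-4-one | CCC1=CC(=O)OC(C)(C)O1
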